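The numbers of this flask were set for the occasion; no experiment stands behind them.

Follow the carrier.

substrate 0.80 M; solid reagent 1.20 M; initiator 8.0 mM; time 10 d

- amount of target at 10 d, in percent of the substrate charged
- the change that raises the amount of target at 10 d, in percent of the substrate charged most ("none" if none brings more than 2 percentage points) (ash / maple / none)
- amount of target at 10 d, in percent of the substrate charged, after maple

- ash: doubling the solubility in step 6, all else as stated
- maple: doubling the dissolution coefficient of step 6, all else as stated

- a species is counted by the substrate in it: one ended chains B counts as two
- for a step with 2 of a species take k times the square, and two of it per event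
- given per volume of solution although it is solid: solid reagent
- at the start none of the solid reagent is in solution
- run time (flask): 10 d

    substrate + initiating radical → capped initiator + first chain carrier (k1 = 51200 M⁻¹ min⁻¹)
    first chain carrier → ended carrier (k2 = 20.3 min⁻¹)
    substrate + second chain carrier → released group + first chain carrier (k3 = 17200 M⁻¹ min⁻¹)
    initiator → 2 initiating radical (k4 = 0.00253 min⁻¹)
    2 second chain carrier → ended chains A (k5 = 1 × 10⁶ M⁻¹ s⁻¹)
    solid reagent ⇌ partner, rate k6*(cs6 - [partner]) while solid is left; crystals form when [partner] > cs6 (cs6 = 0.28 M, k6 = 4.09 × 10⁻⁴ min⁻¹)
    2 first chain carrier → ended chains B (k7 = 1.4 × 10⁷ M⁻¹ s⁻¹)
    partner + first chain carrier → target + second chain carrier (k8 = 11600 M⁻¹ min⁻¹)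

The first chain carrier turns partner into target and becomes the second chain carrier, which takes substrate and returns as the first. The initiator starts each chain, and pairs of first chain carrier end them. I build this up by hand.

1. Main step. The second chain carrier goes back at 13800 min⁻¹, faster than the 3250 min⁻¹ at which the first leaves even at full partner. So the first chain carrier is the resting state, substrate drops out of the rate, and partner is lost pseudo-first-order.

2. Add the initiator. Its half-life is 0.19 d, far shorter than the run. The balance of making and pairing starts the carrier at 1.55 × 10⁻⁷ M, and this level fades at half the initiator's rate. At that starting level pairing removes carrier at 261 min⁻¹, against 20.3 min⁻¹ for the single ending. I call the time integral of step constant times carrier level the carrier dose: how many e-foldings a partner present from the start undergoes. It comes to 1.42, and it holds no substrate. With partner held at solubility throughout, I get 0.399 M of target.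

3. Add the dissolving. The solid feeds at most 1.15 × 10⁻⁴ M min⁻¹, so over the carrier's life it brings 0.0905 M, less than the solubility. Each partner is used with a chance of at most 75.8%, so the number falls to 0.0686 M.

4. The rest. The single ending and slower dissolving near solubility pull lower still, but I commit to 8.59%. Both changes double the feed, and ash also lifts the ceiling, so I choose ash, with maple under 17.2%.

The forecast gives 7%, below my 8.59%, then ash and 11.8%: “Doubling the solubility doubles the partner level at every moment”.

The flask gives 7.05%, and ash is best, with 7 percentage points against 5 points for maple; after maple it gives 12.1%.

In the flask at 1.32 d, partner is made 5.24 times faster than it is used, and the initiator's half-life is 0.19 d. Half of the turnover of the step from substrate and second chain carrier is done by 0.661 d, and at 10.0 d partner in the flask stands at 0.279 M with target at 7.05%. The answer for the flask has moved by 5 points at 28.2 mM of initiator, the nearest such amount above the charge. Feed and dose gave 0.0686 M of target, where the flask holds 0.0564 M. By my reckoning the neighbour flask with 0.32 M of substrate keeps the dose of 1.42, its hand-over still being the faster, so the flask's amount of target predicts 17.6%, and the neighbour flask gives 17.6%.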